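**Plan**

1. The last cut is the ester C–O between the two halves (Yamaguchi). In the acid half, the cyclohexene ring bonds C1–C2 and C5–C6 are cut together as a Diels–Alder reaction (C1 carries the acrylate chain, C2=C3 is the ring alkene, C3 carries CH2OH, C6 carries isopropyl).
2. This works because C1 and C6 are vicinal and cis, so they can be the two alkene carbons of a butenolide. The lactone is a temporary ring: its carbonyl becomes the isopropyl group and its CH(CH2OH)–O carbon becomes the side-chain CH=. C2–C5 comes from a (1Z)-1-silyl-2-(silyloxymethyl)butadiene; the adduct is an allylsilane, and protodesilylation moves the alkene from C3=C4 to C2=C3.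
3. Acid half, forward: diene (hydrostannation, Stille) → cycloaddition → double Grignard addition → periodate cleavage to a lactol → Wittig → dehydration and hydrogenation → acid 17.
4. Alcohol half, forward: cyclohexenone by enamine Michael/aldol → spiro-epoxide → tertiary carbinol → carbonylation → vinyl conjugate addition with kinetic protonation → seven-membered lactone by ring-closing metathesis → diol 31. After the union, one acid step removes SiMe3 (alkene shift), both silyl ethers and the tert-butyl ester.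
5. Stereochemistry: the acid half takes it from the stereocentre of (S)-5-(hydroxymethyl)butenolide (anti addition) and the Z-locked dienophile. The alcohol half takes it from the organocatalytic Michael step (isopropyl carbon), then axial ylide attack, cuprate addition anti to isopropyl and kinetic protonation. The alkene geometries come from the Wittig reaction and from ring constraint.

Key step: step 4

Assumption: the silicon-bearing carbon of 7 is drawn as the endo epimer; the exo epimer would follow the same route, because this centre becomes sp2 in step 23.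

**Route**

Step 1
Reactants: 1 3-(trimethylsilyl)prop-2-yn-1-ol
Product: 2 (E)-2-(tributylstannyl)-3-(trimethylsilyl)prop-2-en-1-ol
Conditions: Bu3SnH, PdCl2(PPh3)2 (2 mol %), THF, 0 °C to rt
Reagents that add atoms: tributyltin hydride CCCC[SnH](CCCC)CCCC
Why: Palladium-catalysed hydrostannation adds H and Sn syn across the silylalkyne with tin on the carbon remote from silicon, so silicon and tin end up trans on the alkene.

Step 2
Reactants: 2 (E)-2-(tributylstannyl)-3-(trimethylsilyl)prop-2-en-1-ol; 3 bromoethene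
Product: 4 (2Z)-2-[(trimethylsilyl)methylidene]but-3-en-1-ol
Conditions: Pd(PPh3)4 (5 mol %), CuI (10 mol %), DMF, 40 °C, sealed vessel
Reagents that add atoms: none
Why: Stille coupling replaces tin by vinyl with retention of alkene geometry, which places silicon trans to the new vinyl group (the outside position that an s-cis diene needs).

Step 3
Reactants: 4 (2Z)-2-[(trimethylsilyl)methylidene]but-3-en-1-ol
Product: 5 tert-butyl(dimethyl){[(2Z)-2-[(trimethylsilyl)methylidene]but-3-en-1-yl]oxy}silane
Conditions: TBSCl, imidazole, CH2Cl2, 0 °C to rt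
Reagents that add atoms: tert-butyldimethylsilyl chloride CC(C)(C)[Si](C)(C)Cl
Why: Standard silylation of a primary alcohol gives an ether that should survive the Grignard, periodate, Wittig, elimination and hydrogenation steps and fall in the final acid step.

Step 4
Reactants: 5 tert-butyl(dimethyl){[(2Z)-2-[(trimethylsilyl)methylidene]but-3-en-1-yl]oxy}silane; 6 (5S)-5-(hydroxymethyl)furan-2(5H)-one
Product: 7 (3S)-5-({[tert-butyl(dimethyl)silyl]oxy}methyl)-3-(hydroxymethyl)-4-(trimethylsilyl)-3a,4,7,7a-tetrahydro-2-benzofuran-1(3H)-one (cis ring fusion; carbocycle anti to the 3-CH2OH group; SiMe3 cis to the lactone ring)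
Conditions: toluene (1 M), BHT (cat.), sealed tube, 150 °C
Reagents that add atoms: none
Why: This is a thermal Diels–Alder reaction, concerted and suprafacial on both partners; its closest known relatives are cycloadditions of 5-substituted butenolides with 2-substituted dienes and with 1-silyl dienes. The cyclohexene ring closes by intermolecular [4+2] cycloaddition, both ring bonds forming in the same event, so there is no separate exo or endo cyclisation. The two ring-fusion stereocentres are cis because the dienophile alkene is held Z inside the lactone, and their absolute configuration follows from the C5 stereocentre of 6, the diene adding to the face anti to the hydroxymethyl group. The step needs the regiochemistry in which the silicon-bearing diene terminus bonds to the lactone β-carbon; the 2-alkyl substituent (para rule relative to the carbonyl-bearing carbon) and the ipso-directing silyl group (β-silicon stabilisation of developing positive charge) both favour it. The silicon-bearing carbon should form mainly as the endo (all-cis) epimer, but endo/exo selectivity is not required because this centre is erased later. The allylsilane created here is the latent form of the C2=C3 ring alkene of the target.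

Step 5
Reactants: 7 (3S)-5-({[tert-butyl(dimethyl)silyl]oxy}methyl)-3-(hydroxymethyl)-4-(trimethylsilyl)-3a,4,7,7a-tetrahydro-2-benzofuran-1(3H)-one
Product: 8 (1S)-1-[3-({[tert-butyl(dimethyl)silyl]oxy}methyl)-6-(2-hydroxypropan-2-yl)-2-(trimethylsilyl)cyclohex-3-en-1-yl]ethane-1,2-diol (ring substituents at C1/C2/C6 all cis)
Conditions: MeMgBr (6 equiv), THF, 0 °C to rt; aq NH4Cl
Reagents that add atoms: methylmagnesium bromide C[Mg]Br
Why: Double Grignard addition to the lactone carbonyl gives the tertiary carbinol that is the isopropyl group in latent form, and the ring stereocentres should stay intact because addition outpaces enolisation of the cis-fused lactone.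

Step 6
Reactants: 8 (1S)-1-[3-({[tert-butyl(dimethyl)silyl]oxy}methyl)-6-(2-hydroxypropan-2-yl)-2-(trimethylsilyl)cyclohex-3-en-1-yl]ethane-1,2-diol
Product: 9 6-({[tert-butyl(dimethyl)silyl]oxy}methyl)-3,3-dimethyl-7-(trimethylsilyl)-1,3,3a,4,7,7a-hexahydro-2-benzofuran-1-ol (cis-fused lactol; anomer mixture)
Conditions: NaIO4, THF/H2O (pH 7 buffer), 0 °C
Reagents that add atoms: none
Why: Periodate glycol cleavage (Malaprade reaction) removes the auxiliary carbon as formaldehyde, and the ring aldehyde so unveiled is trapped at once by the neighbouring tertiary alcohol as the cis-fused lactol, which shields the epimerisable α-carbon.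

Step 7
Reactants: 10 methyl 2-bromo-3-hydroxypropanoate (racemic)
Product: 11 methyl 2-bromo-3-{[tert-butyl(dimethyl)silyl]oxy}propanoate
Conditions: TBSCl, imidazole, CH2Cl2, rt
Reagents that add atoms: tert-butyldimethylsilyl chloride CC(C)(C)[Si](C)(C)Cl
Why: Standard silylation of the primary alcohol prepares the α-bromo ester for phosphonium salt formation.

Step 8
Reactants: 11 methyl 2-bromo-3-{[tert-butyl(dimethyl)silyl]oxy}propanoate
Product: 13 methyl 3-{[tert-butyl(dimethyl)silyl]oxy}-2-(triphenyl-λ5-phosphanylidene)propanoate, via phosphonium bromide 12 (not isolated)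
Conditions: PPh3, toluene, 80 °C; then 1 M NaOH/CH2Cl2, 0 °C
Reagents that add atoms: triphenylphosphine c1ccc(cc1)P(c1ccccc1)c1ccccc1
Why: SN2 displacement of the α-bromo ester by the phosphine and deprotonation of the salt give the ester-stabilised ylide, the usual preparation of Wittig reagents of this class.

Step 9
Reactants: 9 6-({[tert-butyl(dimethyl)silyl]oxy}methyl)-3,3-dimethyl-7-(trimethylsilyl)-1,3,3a,4,7,7a-hexahydro-2-benzofuran-1-ol; 13 methyl 3-{[tert-butyl(dimethyl)silyl]oxy}-2-(triphenyl-λ5-phosphanylidene)propanoate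
Product: 14 methyl (2E)-2-({[tert-butyl(dimethyl)silyl]oxy}methyl)-3-[3-({[tert-butyl(dimethyl)silyl]oxy}methyl)-6-(2-hydroxypropan-2-yl)-2-(trimethylsilyl)cyclohex-3-en-1-yl]prop-2-enoate (ring substituents all cis)
Conditions: PhCO2H (10 mol %), toluene, 90 °C
Reagents that add atoms: none
Why: Wittig olefination of the lactol through its open hydroxy aldehyde with the stabilised α-substituted ylide should give the trisubstituted enoate with the ester trans to the ring carbon (E), and the aldehyde is not prone to conjugate because the ring alkene is still one carbon further away.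

Step 10
Reactants: 14 methyl (2E)-2-({[tert-butyl(dimethyl)silyl]oxy}methyl)-3-[3-({[tert-butyl(dimethyl)silyl]oxy}methyl)-6-(2-hydroxypropan-2-yl)-2-(trimethylsilyl)cyclohex-3-en-1-yl]prop-2-enoate
Product: 15 methyl (2E)-2-({[tert-butyl(dimethyl)silyl]oxy}methyl)-3-[3-({[tert-butyl(dimethyl)silyl]oxy}methyl)-6-(prop-1-en-2-yl)-2-(trimethylsilyl)cyclohex-3-en-1-yl]prop-2-enoate
Conditions: Burgess reagent, toluene, 50 °C
Reagents that add atoms: none
Why: Burgess dehydration (syn elimination through the sulfamate ester) should take a methyl hydrogen and not the single ring methine hydrogen, on statistical grounds and because the isopropylidene isomer would suffer allylic 1,3-strain with the cis side chain.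

Step 11
Reactants: 15 methyl (2E)-2-({[tert-butyl(dimethyl)silyl]oxy}methyl)-3-[3-({[tert-butyl(dimethyl)silyl]oxy}methyl)-6-(prop-1-en-2-yl)-2-(trimethylsilyl)cyclohex-3-en-1-yl]prop-2-enoate
Product: 16 methyl (2E)-2-({[tert-butyl(dimethyl)silyl]oxy}methyl)-3-[3-({[tert-butyl(dimethyl)silyl]oxy}methyl)-6-(propan-2-yl)-2-(trimethylsilyl)cyclohex-3-en-1-yl]prop-2-enoate
Conditions: H2 (1 atm), RhCl(PPh3)3 (5 mol %), benzene/EtOH, rt
Reagents that add atoms: none
Why: Homogeneous hydrogenation with RhCl(PPh3)3 reduces the unhindered 1,1-disubstituted alkene much faster than the two trisubstituted alkenes (allylsilane and enoate), so the isopropyl group is completed without touching a stereocentre.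

Step 12
Reactants: 16 methyl (2E)-2-({[tert-butyl(dimethyl)silyl]oxy}methyl)-3-[3-({[tert-butyl(dimethyl)silyl]oxy}methyl)-6-(propan-2-yl)-2-(trimethylsilyl)cyclohex-3-en-1-yl]prop-2-enoate
Product: 17 (2E)-2-({[tert-butyl(dimethyl)silyl]oxy}methyl)-3-[3-({[tert-butyl(dimethyl)silyl]oxy}methyl)-6-(propan-2-yl)-2-(trimethylsilyl)cyclohex-3-en-1-yl]prop-2-enoic acid
Conditions: LiOH·H2O, THF/MeOH/H2O, 40 °C; then 1 M HCl to pH 4, 0 °C
Reagents that add atoms: lithium hydroxide [Li+].[OH-]
Why: Saponification of the methyl ester frees the acid for coupling, while the primary silyl ethers and the allylsilane should tolerate hydroxide at this temperature.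

Step 13
Reactants: 18 3-methylbutanal; 19 but-3-en-2-one
Product: 21 (4S)-4-(propan-2-yl)cyclohex-2-en-1-one, via keto aldehyde 20 (not isolated)
Conditions: (S)-2-[diphenyl(trimethylsilyloxy)methyl]pyrrolidine (5 mol %), ethyl 3,4-dihydroxybenzoate (20 mol %), neat, 4 °C; then LiOH, i-PrOH, rt
Reagents that add atoms: none
Why: Enamine-catalysed Michael addition sets the stereocentre, the enone approaching the enamine face away from the bulky diphenyl(silyloxy)methyl group, and base-mediated intramolecular aldol condensation then closes the cyclohexenone (Robinson-type annulation).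

Step 14
Reactants: 21 (4S)-4-(propan-2-yl)cyclohex-2-en-1-one
Product: 22 (4S)-2-iodo-4-(propan-2-yl)cyclohex-2-en-1-one
Conditions: I2, pyridine, CH2Cl2, 0 °C to rt
Reagents that add atoms: iodine II
Why: α-Iodination of the enone by pyridine-mediated conjugate addition, iodination and elimination (a Baylis–Hillman-type sequence) involves no stereocentre and gives the handle for the later carbonylation.

Step 15
Reactants: 22 (4S)-2-iodo-4-(propan-2-yl)cyclohex-2-en-1-one
Product: 23 (6S)-4-iodo-6-(propan-2-yl)-1-oxaspiro[2.5]oct-4-ene (epoxide oxygen trans to isopropyl)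
Conditions: Me3S+ I−, KN(SiMe3)2, THF, −20 °C; then 22, −20 to 0 °C
Reagents that add atoms: trimethylsulfonium iodide C[S+](C)C.[I-]
Why: In this Corey–Chaykovsky epoxidation the sulfonium ylide should add 1,2 to the carbonyl along the pseudoaxial trajectory, which puts the new CH2 cis and the oxygen trans to the pseudoequatorial isopropyl group, a preference reinforced by allylic strain between iodine and a pseudoequatorial CH2S+ group.

Step 16
Reactants: 23 (6S)-4-iodo-6-(propan-2-yl)-1-oxaspiro[2.5]oct-4-ene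
Product: 24 (4S)-2-iodo-1-{[(4-methoxyphenyl)methoxy]methyl}-4-(propan-2-yl)cyclohex-2-en-1-ol (hydroxyl trans to isopropyl)
Conditions: 4-methoxybenzyl alcohol (5 equiv), NaH (0.2 equiv), DMF, 50 °C
Reagents that add atoms: 4-methoxybenzyl alcohol COc1ccc(CO)cc1
Why: Alkoxide opening of the 2,2-disubstituted epoxide occurs by SN2 at the primary carbon, so the tertiary C–O bond and its configuration are kept.

Step 17
Reactants: 24 (4S)-2-iodo-1-{[(4-methoxyphenyl)methoxy]methyl}-4-(propan-2-yl)cyclohex-2-en-1-ol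
Product: 25 2-(trimethylsilyl)ethyl 6-hydroxy-6-{[(4-methoxyphenyl)methoxy]methyl}-3-(propan-2-yl)cyclohex-1-ene-1-carboxylate
Conditions: CO (1 atm), Pd(OAc)2 (5 mol %), PPh3 (10 mol %), Et3N, 2-(trimethylsilyl)ethanol, DMF, 60 °C
Reagents that add atoms: carbon monoxide [C-]#[O+]; 2-(trimethylsilyl)ethanol C[Si](C)(C)CCO
Why: Palladium-catalysed alkoxycarbonylation of the alkenyl iodide (oxidative addition, CO insertion, alcoholysis) installs the ring carboxyl carbon without disturbing the adjacent tertiary alcohol.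

Step 18
Reactants: 25 2-(trimethylsilyl)ethyl 6-hydroxy-6-{[(4-methoxyphenyl)methoxy]methyl}-3-(propan-2-yl)cyclohex-1-ene-1-carboxylate
Product: 26 2-(trimethylsilyl)ethyl 6-ethenyl-2-hydroxy-2-{[(4-methoxyphenyl)methoxy]methyl}-5-(propan-2-yl)cyclohexane-1-carboxylate (ester, vinyl and hydroxyl mutually cis; isopropyl trans to vinyl)
Conditions: CH2=CHMgBr (4 equiv), CuBr·SMe2 (20 mol %), Me3SiCl (3 equiv), THF, −78 to −40 °C; then 1 M aq citric acid, THF, 0 °C
Reagents that add atoms: vinylmagnesium bromide C=C[Mg]Br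
Why: Copper-catalysed conjugate addition of the vinyl Grignard reagent, accelerated by Me3SiCl, should occur anti to the adjacent isopropyl group, and kinetic protonation of the silyl ketene acetal on the face opposite the new vinyl group should give the axial ester cis to vinyl.

Step 19
Reactants: 26 2-(trimethylsilyl)ethyl 6-ethenyl-2-hydroxy-2-{[(4-methoxyphenyl)methoxy]methyl}-5-(propan-2-yl)cyclohexane-1-carboxylate; 27 tert-butyl 2-(bromomethyl)prop-2-enoate
Product: 29 3-tert-butoxy-2-methylidene-3-oxopropyl 6-ethenyl-2-hydroxy-2-{[(4-methoxyphenyl)methoxy]methyl}-5-(propan-2-yl)cyclohexane-1-carboxylate (stereochemistry as 26), via ammonium carboxylate 28 (not isolated)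
Conditions: Bu4NF, THF, 0 °C to rt; then 27, rt
Reagents that add atoms: none
Why: Fluoride-induced fragmentation of the 2-(trimethylsilyl)ethyl ester gives the carboxylate, which is alkylated in the same flask by the allylic bromide (SN2 or the degenerate SN2′), an ester exchange that avoids saponification of the epimerisable axial ester.

Step 20
Reactants: 29 3-tert-butoxy-2-methylidene-3-oxopropyl 6-ethenyl-2-hydroxy-2-{[(4-methoxyphenyl)methoxy]methyl}-5-(propan-2-yl)cyclohexane-1-carboxylate
Product: 30 tert-butyl 9-hydroxy-9-{[(4-methoxyphenyl)methoxy]methyl}-1-oxo-6-(propan-2-yl)-1,3,5a,6,7,8,9,9a-octahydro-2-benzoxepine-4-carboxylate (cis ring fusion; stereochemistry as 26)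
Conditions: second-generation Grubbs catalyst (5 mol %), toluene (0.005 M), 80 °C
Reagents that add atoms: none
Why: Ring-closing metathesis between the vinyl group and the 1,1-disubstituted acrylate alkene closes the seven-membered lactone, and the ring enforces the alkene geometry of the target (ring carbon cis to CH2O).

Step 21
Reactants: 30 tert-butyl 9-hydroxy-9-{[(4-methoxyphenyl)methoxy]methyl}-1-oxo-6-(propan-2-yl)-1,3,5a,6,7,8,9,9a-octahydro-2-benzoxepine-4-carboxylate
Product: 31 tert-butyl 9-hydroxy-9-(hydroxymethyl)-1-oxo-6-(propan-2-yl)-1,3,5a,6,7,8,9,9a-octahydro-2-benzoxepine-4-carboxylate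
Conditions: DDQ, CH2Cl2/pH 7 buffer, 0 °C
Reagents that add atoms: none
Why: Oxidative cleavage of the 4-methoxybenzyl ether by DDQ in wet solvent frees the primary alcohol without touching the esters or the electron-poor alkene.

Step 22
Reactants: 17 (2E)-2-({[tert-butyl(dimethyl)silyl]oxy}methyl)-3-[3-({[tert-butyl(dimethyl)silyl]oxy}methyl)-6-(propan-2-yl)-2-(trimethylsilyl)cyclohex-3-en-1-yl]prop-2-enoic acid; 31 tert-butyl 9-hydroxy-9-(hydroxymethyl)-1-oxo-6-(propan-2-yl)-1,3,5a,6,7,8,9,9a-octahydro-2-benzoxepine-4-carboxylate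
Product: 32 ester of acid 17 with the primary hydroxyl of diol 31 (fully protected, silylated precursor of the target)
Conditions: 2,4,6-trichlorobenzoyl chloride, Et3N, THF, rt; then 31, DMAP, toluene, rt
Reagents that add atoms: none
Why: Yamaguchi esterification through the mixed anhydride acylates the primary hydroxyl selectively over the tertiary one and joins the two halves.

Step 23
Reactants: 32 ester of acid 17 with the primary hydroxyl of diol 31
Product: 33 CNP0361406.6 (target)
Conditions: CF3CO2H/CH2Cl2/H2O (10:10:1), 0 °C to rt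
Reagents that add atoms: none
Why: Acid-mediated global deprotection should protodesilylate the allylsilane by SE2′ (proton to the ring CH carbon γ to silicon, then loss of silicon), which moves the ring alkene to its place in the target, while both silyl ethers and the tert-butyl ester are cleaved in the same medium.

**Compound list**

1 | 3-(trimethylsilyl)prop-2-yn-1-ol | C[Si](C)(C)C#CCO | starting material
2 | (E)-2-(tributylstannyl)-3-(trimethylsilyl)prop-2-en-1-ol | C[Si](C)(C)/C=C(\CO)[Sn](CCCC)(CCCC)CCCC | intermediate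
3 | bromoethene | C=CBr | starting material
4 | (2Z)-2-[(trimethylsilyl)methylidene]but-3-en-1-ol | C[Si](C)(C)/C=C(\CO)C=C | intermediate
5 | tert-butyl(dimethyl){[(2Z)-2-[(trimethylsilyl)methylidene]but-3-en-1-yl]oxy}silane | C[Si](C)(C)/C=C(\CO[Si](C)(C)C(C)(C)C)C=C | intermediate
6 | (5S)-5-(hydroxymethyl)furan-2(5H)-one | OC[C@H]1OC(=O)C=C1 | starting material
7 | (3S)-5-({[tert-butyl(dimethyl)silyl]oxy}methyl)-3-(hydroxymethyl)-4-(trimethylsilyl)-3a,4,7,7a-tetrahydro-2-benzofuran-1(3H)-one, cis-fused, SiMe3 cis to the lactone | OC[C@H]1OC(=O)[C@@H]2CC=C(CO[Si](C)(C)C(C)(C)C)[C@H]([Si](C)(C)C)[C@H]12 | intermediate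
8 | (1S)-1-[3-({[tert-butyl(dimethyl)silyl]oxy}methyl)-6-(2-hydroxypropan-2-yl)-2-(trimethylsilyl)cyclohex-3-en-1-yl]ethane-1,2-diol, all-cis ring | OC[C@@H](O)[C@H]1[C@@H]([Si](C)(C)C)C(CO[Si](C)(C)C(C)(C)C)=CC[C@H]1C(C)(C)O | intermediate
9 | 6-({[tert-butyl(dimethyl)silyl]oxy}methyl)-3,3-dimethyl-7-(trimethylsilyl)-1,3,3a,4,7,7a-hexahydro-2-benzofuran-1-ol, cis-fused, anomer mixture | OC1OC(C)(C)[C@@H]2CC=C(CO[Si](C)(C)C(C)(C)C)[C@H]([Si](C)(C)C)[C@H]12 | intermediate
10 | methyl 2-bromo-3-hydroxypropanoate (racemic) | COC(=O)C(Br)CO | starting material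
11 | methyl 2-bromo-3-{[tert-butyl(dimethyl)silyl]oxy}propanoate | COC(=O)C(Br)CO[Si](C)(C)C(C)(C)C | intermediate
12 | (3-{[tert-butyl(dimethyl)silyl]oxy}-1-methoxy-1-oxopropan-2-yl)triphenylphosphonium bromide | COC(=O)C(CO[Si](C)(C)C(C)(C)C)[P+](c1ccccc1)(c1ccccc1)c1ccccc1.[Br-] | intermediate
13 | methyl 3-{[tert-butyl(dimethyl)silyl]oxy}-2-(triphenyl-λ5-phosphanylidene)propanoate | COC(=O)C(CO[Si](C)(C)C(C)(C)C)=P(c1ccccc1)(c1ccccc1)c1ccccc1 | intermediate
14 | methyl (2E)-2-({[tert-butyl(dimethyl)silyl]oxy}methyl)-3-[3-({[tert-butyl(dimethyl)silyl]oxy}methyl)-6-(2-hydroxypropan-2-yl)-2-(trimethylsilyl)cyclohex-3-en-1-yl]prop-2-enoate, all-cis ring | COC(=O)/C(=C/[C@H]1[C@@H]([Si](C)(C)C)C(CO[Si](C)(C)C(C)(C)C)=CC[C@H]1C(C)(C)O)CO[Si](C)(C)C(C)(C)C | intermediate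
15 | methyl (2E)-2-({[tert-butyl(dimethyl)silyl]oxy}methyl)-3-[3-({[tert-butyl(dimethyl)silyl]oxy}methyl)-6-(prop-1-en-2-yl)-2-(trimethylsilyl)cyclohex-3-en-1-yl]prop-2-enoate | COC(=O)/C(=C/[C@H]1[C@@H]([Si](C)(C)C)C(CO[Si](C)(C)C(C)(C)C)=CC[C@H]1C(C)=C)CO[Si](C)(C)C(C)(C)C | intermediate
16 | methyl (2E)-2-({[tert-butyl(dimethyl)silyl]oxy}methyl)-3-[3-({[tert-butyl(dimethyl)silyl]oxy}methyl)-6-(propan-2-yl)-2-(trimethylsilyl)cyclohex-3-en-1-yl]prop-2-enoate | COC(=O)/C(=C/[C@H]1[C@@H]([Si](C)(C)C)C(CO[Si](C)(C)C(C)(C)C)=CC[C@H]1C(C)C)CO[Si](C)(C)C(C)(C)C | intermediate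
17 | (2E)-2-({[tert-butyl(dimethyl)silyl]oxy}methyl)-3-[3-({[tert-butyl(dimethyl)silyl]oxy}methyl)-6-(propan-2-yl)-2-(trimethylsilyl)cyclohex-3-en-1-yl]prop-2-enoic acid | OC(=O)/C(=C/[C@H]1[C@@H]([Si](C)(C)C)C(CO[Si](C)(C)C(C)(C)C)=CC[C@H]1C(C)C)CO[Si](C)(C)C(C)(C)C | intermediate
18 | 3-methylbutanal | CC(C)CC=O | starting material
19 | but-3-en-2-one | CC(=O)C=C | starting material
20 | (2S)-5-oxo-2-(propan-2-yl)hexanal | CC(C)[C@H](CCC(C)=O)C=O | intermediate
21 | (4S)-4-(propan-2-yl)cyclohex-2-en-1-one | CC(C)[C@@H]1CCC(=O)C=C1 | intermediate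
22 | (4S)-2-iodo-4-(propan-2-yl)cyclohex-2-en-1-one | CC(C)[C@@H]1CCC(=O)C(I)=C1 | intermediate
23 | (6S)-4-iodo-6-(propan-2-yl)-1-oxaspiro[2.5]oct-4-ene, epoxide O trans to isopropyl | CC(C)[C@@H]1CC[C@]2(CO2)C(I)=C1 | intermediate
24 | (4S)-2-iodo-1-{[(4-methoxyphenyl)methoxy]methyl}-4-(propan-2-yl)cyclohex-2-en-1-ol, OH trans to isopropyl | CC(C)[C@@H]1CC[C@](O)(COCc2ccc(OC)cc2)C(I)=C1 | intermediate
25 | 2-(trimethylsilyl)ethyl 6-hydroxy-6-{[(4-methoxyphenyl)methoxy]methyl}-3-(propan-2-yl)cyclohex-1-ene-1-carboxylate | CC(C)[C@@H]1CC[C@](O)(COCc2ccc(OC)cc2)C(C(=O)OCC[Si](C)(C)C)=C1 | intermediate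
26 | 2-(trimethylsilyl)ethyl 6-ethenyl-2-hydroxy-2-{[(4-methoxyphenyl)methoxy]methyl}-5-(propan-2-yl)cyclohexane-1-carboxylate | CC(C)[C@@H]1CC[C@](O)(COCc2ccc(OC)cc2)[C@@H](C(=O)OCC[Si](C)(C)C)[C@H]1C=C | intermediate
27 | tert-butyl 2-(bromomethyl)prop-2-enoate | CC(C)(C)OC(=O)C(=C)CBr | starting material
28 | tetrabutylammonium 6-ethenyl-2-hydroxy-2-{[(4-methoxyphenyl)methoxy]methyl}-5-(propan-2-yl)cyclohexane-1-carboxylate | CC(C)[C@@H]1CC[C@](O)(COCc2ccc(OC)cc2)[C@@H](C(=O)[O-])[C@H]1C=C.CCCC[N+](CCCC)(CCCC)CCCC | intermediate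
29 | 3-tert-butoxy-2-methylidene-3-oxopropyl 6-ethenyl-2-hydroxy-2-{[(4-methoxyphenyl)methoxy]methyl}-5-(propan-2-yl)cyclohexane-1-carboxylate | CC(C)[C@@H]1CC[C@](O)(COCc2ccc(OC)cc2)[C@@H](C(=O)OCC(=C)C(=O)OC(C)(C)C)[C@H]1C=C | intermediate
30 | tert-butyl 9-hydroxy-9-{[(4-methoxyphenyl)methoxy]methyl}-1-oxo-6-(propan-2-yl)-1,3,5a,6,7,8,9,9a-octahydro-2-benzoxepine-4-carboxylate | CC(C)[C@@H]1CC[C@](O)(COCc3ccc(OC)cc3)[C@H]2C(=O)OCC(C(=O)OC(C)(C)C)=C[C@@H]12 | intermediate
31 | tert-butyl 9-hydroxy-9-(hydroxymethyl)-1-oxo-6-(propan-2-yl)-1,3,5a,6,7,8,9,9a-octahydro-2-benzoxepine-4-carboxylate | CC(C)[C@@H]1CC[C@](O)(CO)[C@H]2C(=O)OCC(C(=O)OC(C)(C)C)=C[C@@H]12 | intermediate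
32 | ester of acid 17 with the primary hydroxyl of diol 31 | CC(C)[C@@H]1CC[C@](O)(COC(=O)/C(=C/[C@H]2[C@@H]([Si](C)(C)C)C(CO[Si](C)(C)C(C)(C)C)=CC[C@H]2C(C)C)CO[Si](C)(C)C(C)(C)C)[C@H]2C(=O)OCC(C(=O)OC(C)(C)C)=C[C@@H]12 | intermediate
33 | CNP0361406.6 | CC(C)[C@@H]1CC[C@](O)(COC(=O)/C(=C/[C@H]2C=C(CO)CC[C@H]2C(C)C)CO)[C@H]2C(=O)OCC(C(=O)O)=C[C@@H]12 | target

**Step count and risks**

Total steps: 23. Longest linear sequence: 12 steps (steps 1–6, 9–12, 22, 23).

Step 4. The cycloaddition may stall, because the silicon-bearing diene terminus must bond to the hindered β-carbon next to the butenolide stereocentre, or it may give the other regioisomer. The fallback sets out from 5 and removes the regiochemical question with a symmetrical, far more reactive dienophile. Maleic anhydride in toluene at rt should give the racemic cis-anhydride F1. MeMgBr (2 equiv, THF, −78 °C) should add twice to the carbonyl remote from the silicon-bearing carbon, the less hindered one, to give the γ,γ-dimethyl lactone F2. Reduction with i-Bu2AlH at −78 °C then gives lactol 9, where the fallback rejoins the route. The material is racemic from there; the antipodal series is removed by chromatography as the diastereomer of 32 after the union with enantiopure 31.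

Step 18. The conjugate addition may be slow, since the β-carbon lies next to the isopropyl carbon and the α-carbon next to the quaternary carbinol, or the cis relationship may be lost through unselective protonation or retro-aldol of the β-hydroxy ester. The fallback sets out from 24 and raises the acceptor to the aldehyde level. Palladium-catalysed formylation (CO, Bu3SnH, Pd(PPh3)4) gives the enal F3, and enals take up vinylmagnesium bromide under CuBr·SMe2/Me3SiCl catalysis far more readily. Low-temperature protonation of the silyl enol ether gives the cis aldehyde F4, which is oxidised at once (NaClO2, NaH2PO4, 2-methylbut-2-ene) to the acid F5. Alkylation with 27 (Cs2CO3, DMF) then gives 29, where the fallback rejoins the route.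

Step 23. Three acid-mediated events run in one flask, so the newly formed trisubstituted alkene or the tertiary alcohol may isomerise or eliminate before the tert-butyl ester is fully cleaved. The fallback sets out from 16 and takes the silicon helper out before the union. TsOH·H2O in MeOH/CH2Cl2 should effect protodesilylation with alkene transposition and strip both silyl ethers, giving the diol ester F6. Re-silylation (TBSCl, imidazole) gives the bis-silyl ether F7, and LiOH gives the acid F8. Yamaguchi coupling with 31 gives the ester F9. HF·pyridine followed by brief CF3CO2H/CH2Cl2 then removes only the silyl ethers and the tert-butyl ester and gives 33, where the fallback ends.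

**Further compounds**

F1 | step 4 | 5-({[tert-butyl(dimethyl)silyl]oxy}methyl)-4-(trimethylsilyl)-3a,4,7,7a-tetrahydro-2-benzofuran-1,3-dione (racemic cis-anhydride, one enantiomer drawn) | O=C1OC(=O)[C@@H]2CC=C(CO[Si](C)(C)C(C)(C)C)[C@H]([Si](C)(C)C)[C@H]12
F2 | step 4 | 6-({[tert-butyl(dimethyl)silyl]oxy}methyl)-3,3-dimethyl-7-(trimethylsilyl)-3a,4,7,7a-tetrahydro-2-benzofuran-1(3H)-one (racemic, one enantiomer drawn) | O=C1OC(C)(C)[C@@H]2CC=C(CO[Si](C)(C)C(C)(C)C)[C@H]([Si](C)(C)C)[C@H]12
F3 | step 18 | 6-hydroxy-6-{[(4-methoxyphenyl)methoxy]methyl}-3-(propan-2-yl)cyclohex-1-ene-1-carbaldehyde | CC(C)[C@@H]1CC[C@](O)(COCc2ccc(OC)cc2)C(C=O)=C1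
F4 | step 18 | 6-ethenyl-2-hydroxy-2-{[(4-methoxyphenyl)methoxy]methyl}-5-(propan-2-yl)cyclohexane-1-carbaldehyde | CC(C)[C@@H]1CC[C@](O)(COCc2ccc(OC)cc2)[C@@H](C=O)[C@H]1C=C
F5 | step 18 | 6-ethenyl-2-hydroxy-2-{[(4-methoxyphenyl)methoxy]methyl}-5-(propan-2-yl)cyclohexane-1-carboxylic acid | CC(C)[C@@H]1CC[C@](O)(COCc2ccc(OC)cc2)[C@@H](C(=O)O)[C@H]1C=C
F6 | step 23 | methyl (2E)-2-(hydroxymethyl)-3-[(1R,6S)-3-(hydroxymethyl)-6-(propan-2-yl)cyclohex-2-en-1-yl]prop-2-enoate | COC(=O)/C(=C/[C@H]1C=C(CO)CC[C@H]1C(C)C)CO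
F7 | step 23 | methyl (2E)-2-({[tert-butyl(dimethyl)silyl]oxy}methyl)-3-[(1R,6S)-3-({[tert-butyl(dimethyl)silyl]oxy}methyl)-6-(propan-2-yl)cyclohex-2-en-1-yl]prop-2-enoate | COC(=O)/C(=C/[C@H]1C=C(CO[Si](C)(C)C(C)(C)C)CC[C@H]1C(C)C)CO[Si](C)(C)C(C)(C)C
F8 | step 23 | (2E)-2-({[tert-butyl(dimethyl)silyl]oxy}methyl)-3-[(1R,6S)-3-({[tert-butyl(dimethyl)silyl]oxy}methyl)-6-(propan-2-yl)cyclohex-2-en-1-yl]prop-2-enoic acid | OC(=O)/C(=C/[C@H]1C=C(CO[Si](C)(C)C(C)(C)C)CC[C@H]1C(C)C)CO[Si](C)(C)C(C)(C)C
F9 | step 23 | ester of acid F8 with the primary hydroxyl of diol 31 | CC(C)[C@@H]1CC[C@](O)(COC(=O)/C(=C/[C@H]2C=C(CO[Si](C)(C)C(C)(C)C)CC[C@H]2C(C)C)CO[Si](C)(C)C(C)(C)C)[C@H]2C(=O)OCC(C(=O)OC(C)(C)C)=C[C@@H]12
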